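**Retrosynthetic overview**
1. The dioxane ring is closed last. Cutting Cα–O3′ gives an open-chain "seco" flavone with a 4-alkylguaiacol and a free 3′-OH. The forward step is an anodic C–H/O–H ring closure through a p-quinone methide, with trans geometry dictated by Cβ.
2. The seco flavone comes from a tetrabenzyl flavone by global hydrogenolysis. That flavone comes from a 2′-hydroxychalcone (I2/DMSO), made by Claisen–Schmidt condensation of an aryl aldehyde with dibenzyl phloroacetophenone.
3. In the aldehyde, Cβ–O4′ is cut. The forward step is a 4-OH-selective Mitsunobu inversion of a homobenzylic secondary alcohol with 5-hydroxyvanillin.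
4. In the alcohol, aryl–Cα is cut. The forward step is Cu-catalysed ArMgBr opening of (R)-benzyl glycidyl ether, which carries the only purchased stereocentre.
5. Ring order: chromone pyranone ring (step 4), then 1,4-dioxane ring (step 6).

Locants: Cα is the benzylic carbon of the C3 chain (C-3 of the final benzodioxine). Cβ is the carbon bearing CH2OH (C-2). 3′/4′/5′ are flavone B-ring positions.
Assumption: compounds 1, 2 (≥99% ee), 4 and 6 are catalogue items.

**Route**

Step 1
Reactants: 1, 1-(benzyloxy)-4-bromo-2-methoxybenzene; 2, (R)-benzyl glycidyl ether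
Product: 3, (2R)-1-(benzyloxy)-3-[4-(benzyloxy)-3-methoxyphenyl]propan-2-ol
Conditions: 1 (1.3 equiv), Mg, THF, reflux; CuI (10 mol %), −30 °C; then 2, −30 → 0 °C
Reagents that add atoms: none
Why: Cu-catalysed Grignard epoxide opening attacks only the unsubstituted terminus, so the C–O stereocentre is untouched and the purchased configuration is carried over as (R).

Step 2
Reactants: 3; 4, 3,4-dihydroxy-5-methoxybenzaldehyde (5-hydroxyvanillin, 1.5 equiv)
Product: 5, 4-{[(2S)-1-(benzyloxy)-3-[4-(benzyloxy)-3-methoxyphenyl]propan-2-yl]oxy}-3-hydroxy-5-methoxybenzaldehyde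
Conditions: PPh3, DIAD (slow addition), THF, 0 °C → rt
Reagents that add atoms: none
Why: In this Mitsunobu etherification the betaine deprotonates only the more acidic 4-OH (para to CHO, about 2 pKa units below 3-OH), and that phenoxide displaces the oxyphosphonium by clean SN2 at a non-benzylic carbon, inverting Cβ from R to S.

Step 3
Reactants: 5; 6, 1-[2,4-bis(benzyloxy)-6-hydroxyphenyl]ethan-1-one
Product: 7, the (E)-2′-hydroxychalcone, (2E)-1-[2,4-bis(benzyloxy)-6-hydroxyphenyl]-3-(aryl)prop-2-en-1-one, where aryl is the 3-hydroxy-5-methoxy-4-O-[(S)-alkyl]phenyl unit of 5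
Conditions: KOH (50% aq, about 15 equiv), EtOH–THF, rt, 48 h
Reagents that add atoms: none
Why: Claisen–Schmidt aldol condensation tolerates a free meta-phenol (isovanillin-type aldehydes behave this way), and Cβ has no acidic hydrogen or β-leaving pathway, so it is not at risk.

Step 4
Reactants: 7
Product: 8, 5,7-bis(benzyloxy)-2-(4-{[(2S)-1-(benzyloxy)-3-[4-(benzyloxy)-3-methoxyphenyl]propan-2-yl]oxy}-3-hydroxy-5-methoxyphenyl)-4H-chromen-4-one
Conditions: I2 (10 mol %), DMSO, 130 °C, 3 h; aq Na2S2O3
Reagents that add atoms: none
Why: I2/DMSO oxidative cyclisation (oxa-Michael, then iodination and HI loss, with DMSO re-oxidising HI) is the standard chalcone-to-flavone conversion and is compatible with benzyl ethers and a free 3′-OH.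

Step 5
Reactants: 8
Product: 9, 5,7-dihydroxy-2-(3-hydroxy-4-{[(2S)-1-hydroxy-3-(4-hydroxy-3-methoxyphenyl)propan-2-yl]oxy}-5-methoxyphenyl)-4H-chromen-4-one (the seco flavone)
Conditions: H2 (1 atm), 20% Pd(OH)2/C, THF–MeOH 1:1, rt, 16 h
Reagents that add atoms: none (H2 only)
Why: Catalytic hydrogenolysis removes all four O-benzyl groups at once, and at this stage no ring benzylic C–O bond exists that could be cleaved, since Cβ–OAr is only homobenzylic.

Step 6
Reactants: 9
Product: 10, 5′-methoxyhydnocarpin, 2-[(2R,3R)-3-(4-hydroxy-3-methoxyphenyl)-2-(hydroxymethyl)-8-methoxy-2,3-dihydro-1,4-benzodioxin-6-yl]-5,7-dihydroxy-4H-chromen-4-one. The Cβ descriptor changes from S to R only because Cα now outranks CH2OH; no bond at Cβ changes.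
Conditions: undivided cell, graphite felt (+) / Pt (−), nBu4NPF6 (0.1 M), 2,6-lutidine (2 equiv), MeCN–HFIP 4:1, 5 mM in 9, 1 mA cm⁻², 2.1 F mol⁻¹, N2, rt
Reagents that add atoms: none
Why: Proposed new method: this is an anodic dehydrogenative benzylic C(sp3)–H/phenol O–H coupling, in which the 4-alkylguaiacol, the most electron-rich arene in 9 (the other three phenols sit on chromone-conjugated rings and should oxidise at least 0.3 V later), undergoes an ECE two-electron oxidation to the phenoxenium ion under buffered, non-basic conditions, lutidine removes a Cα proton to give the p-quinone methide (the same intermediate as in oxidative coniferyl alcohol/catechol couplings, but with Cβ already fixed), and the adjacent 3′-OH adds 6-exo-trig with aryl and CH2OH both pseudo-equatorial in a reversible oxa-Michael closure that funnels to the trans-(αR,βR) isomer while H2 is released at the cathode; the closest known reaction types are anodic benzylic functionalisation of 4-alkylphenols via quinone methides with external nucleophiles and Ag(I)-mediated biomimetic benzodioxane formation, and what has not been shown is the intramolecular, substrate-diastereocontrolled ring closure on an unprotected flavone.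

**Compound list**

| No. | Name | SMILES | Role |
|---|---|---|---|
| 1 | 1-(benzyloxy)-4-bromo-2-methoxybenzene | COc1cc(Br)ccc1OCc1ccccc1 | starting material |
| 2 | (R)-benzyl glycidyl ether | C1[C@@H](O1)COCc2ccccc2 | starting material (chiral) |
| 3 | (2R)-1-(benzyloxy)-3-[4-(benzyloxy)-3-methoxyphenyl]propan-2-ol | COc1cc(C[C@@H](O)COCc2ccccc2)ccc1OCc1ccccc1 | intermediate |
| 4 | 3,4-dihydroxy-5-methoxybenzaldehyde | COc1cc(C=O)cc(O)c1O | starting material |
| 5 | (S)-4-O-alkyl-3-hydroxy-5-methoxybenzaldehyde | COc1cc(C[C@H](Oc2c(O)cc(C=O)cc2OC)COCc2ccccc2)ccc1OCc1ccccc1 | intermediate |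
| 6 | 1-[2,4-bis(benzyloxy)-6-hydroxyphenyl]ethan-1-one | CC(=O)c1c(O)cc(OCc2ccccc2)cc1OCc1ccccc1 | starting material |
| 7 | (E)-2′-hydroxy-4′,6′-bis(benzyloxy)chalcone of 5 | COc1cc(C[C@H](Oc2c(O)cc(/C=C/C(=O)c3c(O)cc(OCc4ccccc4)cc3OCc3ccccc3)cc2OC)COCc2ccccc2)ccc1OCc1ccccc1 | intermediate |
| 8 | tetrabenzyl seco flavone | COc1cc(C[C@H](Oc2c(O)cc(-c3cc(=O)c4c(OCc5ccccc5)cc(OCc5ccccc5)cc4o3)cc2OC)COCc2ccccc2)ccc1OCc1ccccc1 | intermediate |
| 9 | seco flavone (pentahydroxy) | COc1cc(C[C@H](Oc2c(O)cc(-c3cc(=O)c4c(O)cc(O)cc4o3)cc2OC)CO)ccc1O | intermediate |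
| 10 | 5′-methoxyhydnocarpin, (2R,3R) | COc1cc([C@H]2Oc3cc(-c4cc(=O)c5c(O)cc(O)cc5o4)cc(OC)c3O[C@@H]2CO)ccc1O | target |

**Totals**
Total steps: 6. Longest linear sequence: 6.

**Three steps most likely to fail**

1. **Step 6 (new anodic ring closure).**
   - Risks: C5–C5 dimerisation of the guaiacol and electrode fouling. The product keeps a guaiacol unit and may over-oxidise. The quinone methide could tautomerise to the enol ether, which would erode Cβ.
   - Fallback (known chemistry): carry Cα already oxygenated.
     - Add the Grignard from 1 to (S)-2,3-O-isopropylideneglyceraldehyde (derived from L-ascorbic acid).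
     - Silylate the Cα-OH and exchange the acetonide for a primary ether.
     - Invert Cβ by Mitsunobu reaction with 4, then build the flavone as in steps 3–5.
     - Close the ring by acid-promoted ionisation of the p-hydroxybenzylic alcohol. This is the established trans-selective closure of 2-aryl-3-hydroxymethyl-1,4-benzodioxanes, and the Cα epimer mixture does not matter.
     - The cost is about 3–4 extra steps.

2. **Step 2 (Mitsunobu on a free, doubly ortho-flanked catechol OH).**
   - Risks: catechol–phosphorane formation, 3-O or bis-alkylation, and elimination to the styrene.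
   - Fallback: make the same C–O bond from the arene side with retention. Run SNAr of the potassium alkoxide of ent-3 (from (S)-benzyl glycidyl ether) on 3-(benzyloxy)-4-fluoro-5-methoxybenzaldehyde. The extra benzyl group is removed in step 5.

3. **Step 5 (four-fold hydrogenolysis, including a slow primary alkyl benzyl ether).**
   - Risks: incomplete cleavage, or reduction of the flavone C2=C3 bond.
   - Fallback: change to an all-acid-labile protecting scheme. Use MOM-protected 4-bromoguaiacol, (R)-trityl glycidyl ether and 2-hydroxy-4,6-bis(methoxymethoxy)acetophenone, and unmask everything with HCl/MeOH before the electrolysis.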